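**Assumption:** The stilbenes 4, 6 and 12 are expected as mixtures of (E) and (Z) isomers and are carried on as such, because step 9 saturates both double bonds; their SMILES therefore carry no double-bond descriptors. The target has no stereocentre.

## Structural features

The target (C28H24O6) is a 17-membered macrocyclic bis(bibenzyl) built from four benzene rings: ring A (3-aryloxy-4,5-dihydroxyphenyl), ring B (para-phenylene), ring C (2-aryloxy-3,4-dihydroxyphenyl) and ring D (ortho-phenylene). The rings are joined in the order D–A–B–C–D by a CH2CH2 bridge (D to A), a diaryl ether oxygen (A to B), a second CH2CH2 bridge (B to C) and a second diaryl ether oxygen (C to D). There is no stereocentre and no fixed axis or plane of chirality, so no stereocentres stand next to each other. The fragile groups are the two catechols on rings A and C, which air oxidises to ortho-quinones, most readily in base; they are best kept as ethers until the last step. The real difficulty is the C–O–D ether. Its ring C carbon (C2) lies between the bridge-bearing C1 and the hydroxyl-bearing C3, its ring D carbon has the other bridge ortho to it, and neither ring carries an activating group, so SNAr is not available and copper-mediated coupling at a doubly ortho-substituted halide is slow. The A–O–B ether is ordinary by comparison, because ring B can be brought in as a para-formyl fluoroarene. The key step exploits the C1(alkyl)–C2(O-aryl)–C3(OH) triad of ring C: with C3 as a carbonyl and C2 as a diazo carbon, ring C is an ortho-quinone diazide, and carbenoid insertion into the O–H of the ring D phenol produces exactly this pattern while closing the macrocycle.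

## Logic of the disconnections

**17 to 16.** The three O–CH3 bonds (two on ring A, one on ring C) are cut. Methyl ethers keep both catechols masked through every earlier step and leave the ring D phenol as the only O–H in the key-step substrate. The gain is that no oxidation-prone catechol is handled before the end. The demand is a demethylation that spares both diaryl ethers, and an air-free work-up.

**16 to 15.** The bond between ring C C2 and the ring D oxygen is cut, which opens the 17-membered ring. This is the most hindered bond of the molecule, and cutting it last in the retrosynthesis means that the forward ring closure and the hindered etherification are one event. The seco compound 15 is a linear chain of four rings with the ring C oxygen at C3 as a carbonyl and C2 as a diazo carbon. The forward step must favour intramolecular O–H insertion over every other fate of the carbenoid.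

**15 to 13 (through 14).** The C=N2 unit is traced back to C–NH2 with the C3 oxygen as a free hydroxyl. An ortho-aminophenol is the standard source of an ortho-quinone diazide. The demand is a diazotisation that leaves the free, electron-rich ring D phenol untouched (no C-nitrosation, no azo coupling).

**13 to 12.** Five functional-group changes are grouped into one reduction: both CH2CH2 bridges come from CH=CH, the amine from a nitro group, and the two free hydroxyls (ring C C3 and ring D) from benzyl ethers. This is the main design choice for the precursor: benzyl is used for exactly the two oxygens that must be free in 13, methyl for the three that must stay masked, so no separate deprotection step is needed. The demand is that one hydrogenation does all five jobs and that the air-sensitive product is used at once.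

**12 to 6 and 11.** The B–C double bond is cut (Wittig). This is the convergent junction: an aldehyde carrying rings D, A and B meets a ylide carrying ring C. The nitro group stabilises the ylide, so a mild base suffices.

**11 to 10, 9, 8 and 7.** The C–P bond, the C–Br bond, the benzylic C–O oxidation level and the O-benzyl bond are traced back in turn. 7 already has the full ring C substitution pattern (formyl carbon for the bridge, nitro for the future diazo carbon, hydroxyl for the future carbonyl, methoxy), so no aromatic substitution is needed on ring C.

**6 to 4 and 5.** The bond between the ring A oxygen and the ring B carbon is cut (SNAr). The para-formyl group of 5 activates the fluoride and then serves as the handle for the B–C olefination. The demand is that the ring A phenol is the only free phenol at this stage, which the ring D benzyl ether secures.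

**4 to 2 and 3; 2 to 1.** The D–A double bond is cut (Wittig), then the C–P bond. 3 is used with its phenol free, which saves a protection and deprotection pair; the forward step must tolerate a phenoxide on the aldehyde partner.

## Other disconnections considered

**Alternative 1:** Ring B itself is taken apart into a four-carbon and a two-carbon piece. The seco compound A1 carries a 2-aryloxybuta-1,3-diene on the ring A oxygen and a terminal ynone (HC≡C–C(=O)–CH2–) on ring C. Heating A1 at high dilution would form two C–C bonds in an intramolecular Diels–Alder reaction and give the macrocyclic 1,4-cyclohexadienyl ketone A2. Dehydrogenation to the arene, reduction of the aryl ketone to CH2 and demethylation would follow.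
- In favour: ring B and the macrocycle are made together, the "para" orientation of a 2-oxygenated diene with an acyl alkyne matches the 1,4-pattern of ring B, and the reaction needs no metal.
- Against: the diene is an acid-labile enol ether (accessible, for example, by methylenation of an aryl acrylate with Cp2TiMe2) and the ynone is a polymerisable Michael acceptor, and both must survive on one molecule. A cycloaddition through a 17-membered transition state needs heat at concentrations where the ynone is unlikely to last. Three steps follow the ring closure. The hindered C–O–D ether still has to be made earlier by a conventional coupling at the doubly ortho-substituted ring C carbon.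
- Comparison: on structure, it works on the least hindered ring and leaves the hardest bond to older chemistry, whereas the chosen plan makes the hardest bond in the ring-closing step. On mechanism, a concerted cycloaddition has no stray intermediates and rests on well-known pericyclic reactivity; here Alternative 1 is the better of the two. On step economy the chosen plan is shorter (one step after the key step instead of three, and no separate synthesis of the hindered ether). Both need high dilution; on that point they are equal.

**Alternative 2:** The bond between ring A carbon and the ether oxygen to ring B is cut. The seco bis-phenol A3 has a 3,5-dibromo-4-hydroxyphenyl ring A and a 3,5-dichloro-4-hydroxyphenyl ring B. Anodic oxidation in methanol with LiClO4 would convert the dibromophenol into an electrophilic dienone-type species, the dichlorophenol oxygen would add at a bromine-bearing ortho carbon, and zinc reduction would rearomatise with loss of that bromine to give the macrocyclic bromophenol A4.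
- In favour: it follows the likely biogenesis (phenol oxidative coupling), the halogens block C–C coupling and place the ether ortho to a hydroxyl as ring A requires, and the reacting phenols need no protecting groups. It forms the less hindered of the two ethers and belongs to a known reaction type for macrocyclic diaryl ethers; on precedent it is better than the chosen key step.
- Against: A4 still has bromine where ring A needs its second hydroxyl, so a hydroxylation next to a free phenol, removal of two chlorines and demethylation follow (at least three steps). Four halogens are installed and none remains in the target. Which ring is oxidised depends on a small difference in oxidation potential. Electrolysis at high dilution is awkward to scale. The hindered C–O–D ether must again exist before the key step.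
- Comparison: on structure, it closes the ring at the easy ether and the chosen plan at the hard one. On mechanism, it uses an electrochemically generated electrophile and the chosen plan a catalytic carbenoid; both can oligomerise. On step economy the chosen plan is clearly shorter after the ring closure and needs no sacrificial halogens.

**Alternative 3:** The bond between ring A and the first carbon of the D–A bridge is cut. The seco compound A5 carries an aryl iodide on ring A and a vinyl group ortho to the ether oxygen on ring D. Pd(OAc)2 with tri(ortho-tolyl)phosphine and triethylamine at high dilution would give the macrocyclic (E)-stilbene A6 by Heck coupling; hydrogenation and demethylation would finish the synthesis.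
- In favour: this is the most thoroughly established reaction of the four, the new bond forms at an aryl carbon flanked by two hydrogens, functional-group tolerance is broad, and no diazonium or diazo intermediate is handled. On precedent and on operational safety it is better than the chosen plan, and with two steps after the key step it is nearly equal on that count.
- Against: an (E)-stilbene next to the ortho-phenylene ring D has to fit into the 17-membered ring. At high dilution the turnover of zerovalent palladium is slow and the catalyst is liable to aggregate. Arylation at the internal alkene carbon would give a 1,1-diarylethene in a 16-membered ring. Again the hindered C–O–D ether must be prepared beforehand by intermolecular coupling.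
- Comparison: on structure, it closes the ring at an unhindered C–C bond and the chosen plan at the hindered C–O bond. On mechanism, palladium-mediated oxidative addition and insertion are well understood, whereas carbenoid O–H insertion of an ortho-quinone diazide is not established. On step economy the chosen plan saves the separate hindered ether synthesis and one step after the ring closure.

Key step: step 11

## Route

Step 1
Reactants: 1 2-(benzyloxy)benzyl alcohol
Product: 2 [2-(benzyloxy)benzyl]triphenylphosphonium bromide
Conditions: PPh3·HBr (1.05 equiv), MeCN, reflux
Reagents that add atoms: triphenylphosphine hydrobromide, [Br-].[PH+](c1ccccc1)(c1ccccc1)c1ccccc1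
Why: Direct conversion of a benzylic alcohol into its phosphonium salt: the acid activates the hydroxyl of the ortho-alkoxybenzylic alcohol, bromide displaces water, and PPh3 quaternises the benzyl bromide in the same flask. The aryl benzyl ether is stable to the stoichiometric, quickly consumed acid.

Step 2
Reactants: 2 [2-(benzyloxy)benzyl]triphenylphosphonium bromide; 3 3-hydroxy-4,5-dimethoxybenzaldehyde
Product: 4 5-{2-[2-(benzyloxy)phenyl]ethenyl}-2,3-dimethoxyphenol (E/Z mixture)
Conditions: KOtBu (2.3 equiv), THF, 0 °C to rt
Reagents that add atoms: none
Why: Wittig olefination with a semi-stabilised benzyl ylide; the second equivalent of base turns the phenol of 3 into a phenoxide that is meta to the formyl group and so does not deactivate it by conjugation. The alkene geometry is irrelevant because the double bond is hydrogenated in step 9.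

Step 3
Reactants: 4 5-{2-[2-(benzyloxy)phenyl]ethenyl}-2,3-dimethoxyphenol; 5 4-fluorobenzaldehyde
Product: 6 4-(5-{2-[2-(benzyloxy)phenyl]ethenyl}-2,3-dimethoxyphenoxy)benzaldehyde (E/Z mixture)
Conditions: K2CO3, DMF, 120 °C
Reagents that add atoms: none
Why: Nucleophilic aromatic substitution by addition–elimination: the ring A phenoxide adds para to the formyl group of 5 and fluoride leaves. The ring D oxygen is a benzyl ether, so only the ring A oxygen can react.

Step 4
Reactants: 7 3-hydroxy-4-methoxy-2-nitrobenzaldehyde
Product: 8 3-(benzyloxy)-4-methoxy-2-nitrobenzaldehyde
Conditions: BnBr, K2CO3, DMF, 60 °C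
Reagents that add atoms: benzyl bromide, BrCc1ccccc1
Why: Williamson etherification of an acidic ortho-nitrophenol; the benzyl group removes the acidic proton for the later ylide chemistry and is cleaved without an extra step in the hydrogenation of step 9.

Step 5
Reactants: 8 3-(benzyloxy)-4-methoxy-2-nitrobenzaldehyde
Product: 9 [3-(benzyloxy)-4-methoxy-2-nitrophenyl]methanol
Conditions: NaBH4, MeOH/THF, 0 °C
Reagents that add atoms: none
Why: Hydride reduction of an electron-poor aryl aldehyde; NaBH4 does not touch the nitro group or the benzyl ether.

Step 6
Reactants: 9 [3-(benzyloxy)-4-methoxy-2-nitrophenyl]methanol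
Product: 10 2-(benzyloxy)-4-(bromomethyl)-1-methoxy-3-nitrobenzene
Conditions: PBr3, CH2Cl2, 0 °C to rt
Reagents that add atoms: phosphorus tribromide, BrP(Br)Br
Why: Conversion of a primary benzylic alcohol into the bromide through its phosphite ester and SN2 attack of bromide; no cation-prone or acid-labile group is present.

Step 7
Reactants: 10 2-(benzyloxy)-4-(bromomethyl)-1-methoxy-3-nitrobenzene
Product: 11 {[3-(benzyloxy)-4-methoxy-2-nitrophenyl]methyl}triphenylphosphonium bromide
Conditions: PPh3, toluene, 90 °C
Reagents that add atoms: triphenylphosphine, c1ccc(cc1)P(c1ccccc1)c1ccccc1
Why: SN2 quaternisation of PPh3 by a benzylic bromide; the salt should precipitate from toluene, and the temperature is far below that at which phosphines deoxygenate nitroarenes.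

Step 8
Reactants: 6 4-(5-{2-[2-(benzyloxy)phenyl]ethenyl}-2,3-dimethoxyphenoxy)benzaldehyde; 11 {[3-(benzyloxy)-4-methoxy-2-nitrophenyl]methyl}triphenylphosphonium bromide
Product: 12 2-(benzyloxy)-4-{2-[4-(5-{2-[2-(benzyloxy)phenyl]ethenyl}-2,3-dimethoxyphenoxy)phenyl]ethenyl}-1-methoxy-3-nitrobenzene (mixture of alkene isomers)
Conditions: K2CO3, 18-crown-6 (cat.), CH2Cl2, reflux
Reagents that add atoms: none
Why: Wittig olefination with an ortho-nitrobenzyl ylide, which is acidified by the nitro group and so forms under mild solid–liquid conditions. Both alkene geometries converge in step 9.

Step 9
Reactants: 12 2-(benzyloxy)-4-{2-[4-(5-{2-[2-(benzyloxy)phenyl]ethenyl}-2,3-dimethoxyphenoxy)phenyl]ethenyl}-1-methoxy-3-nitrobenzene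
Product: 13 2-amino-3-{2-[4-(5-{2-(2-hydroxyphenyl)ethyl}-2,3-dimethoxyphenoxy)phenyl]ethyl}-6-methoxyphenol
Conditions: H2 (1 atm), Pd/C (10% Pd on carbon), EtOAc/EtOH, rt; filtered under Ar and used at once
Reagents that add atoms: none
Why: Heterogeneous catalytic hydrogenation: one catalyst saturates both stilbene double bonds, reduces the nitro group to the amine and hydrogenolyses both benzylic C–O bonds. Methyl ethers and diaryl ethers are inert under these conditions.

Step 10
Reactants: 13 2-amino-3-{2-[4-(5-{2-(2-hydroxyphenyl)ethyl}-2,3-dimethoxyphenoxy)phenyl]ethyl}-6-methoxyphenol
Product: 15 6-diazo-5-{2-[4-(5-{2-(2-hydroxyphenyl)ethyl}-2,3-dimethoxyphenoxy)phenyl]ethyl}-2-methoxycyclohexa-2,4-dien-1-one (seco ortho-quinone diazide with free ring D phenol), via diazonium chloride 14 (not isolated)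
Conditions: isoamyl nitrite (1.05 equiv), HCl (2 equiv, in dioxane), THF/EtOH, −10 °C, dark; then aq. NaHCO3 to pH 7, CH2Cl2; kept in solution, never taken to dryness
Reagents that add atoms: isoamyl nitrite, CC(C)CCON=O
Why: Diazotisation of the aryl amine (N-nitrosation, then loss of water) in acid, where the ring D phenol is neither nitrosated at a competitive rate nor ionised for azo coupling. The ortho-hydroxy diazonium ion is far more acidic than an ordinary phenol, so buffering to neutral pH removes only that proton and gives the neutral quinone diazide.

Step 11
Reactants: 15 6-diazo-5-{2-[4-(5-{2-(2-hydroxyphenyl)ethyl}-2,3-dimethoxyphenoxy)phenyl]ethyl}-2-methoxycyclohexa-2,4-dien-1-one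
Product: 16 tri-O-methyl macrocycle: the 17-membered ring of the target with methoxy groups at both ring A oxygens and at ring C C4, and a free hydroxyl at ring C C3 next to the new ether at C2
Conditions: Rh2(OAc)4 (5 mol%), 4 Å molecular sieves, ClCH2CH2Cl, 60 °C, syringe-pump addition of 15 over 12 h (final concentration about 1 mM), Ar, dark
Reagents that add atoms: none
Why: Proposed new method: Rh2(OAc)4, a dimer of divalent rhodium, should expel N2 from the diazo carbon of 15 (ring C C2) and give a quinoid carbenoid whose empty orbital is part of the ring π system; the lone pair of the ring D phenol oxygen adds to this carbon, the metal leaves, and the resulting zwitterion is already an aromatic aryloxonium phenoxide, so a proton shift from the oxonium oxygen to the neighbouring C3 oxygen gives 16 directly and no separate dienone-to-phenol tautomerisation need be invoked. The closest known reaction types are the Rh2(OAc)4-catalysed O–H insertion of cyclic 2-diazo-1,3-diketones into phenols followed by aromatisation to hindered diaryl ethers, and rhodium carbenoid arylations with quinone diazides; new here are the use of an ortho-quinone diazide for a phenol O–H insertion and its use to close a macrocycle. The 17-membered ring closes end to end by attack of the exocyclic ring D oxygen on the ring C carbenoid carbon, and slow addition to a dilute solution keeps the stationary concentration of the carbenoid below the level at which two chains meet. No stereocentre is formed. The step needs chemoselectivity for O–H insertion over Wolff ring contraction, over attack on ring B or on C–H bonds, and over intermolecular insertion. A metal-bound carbenoid generated in the dark at 60 °C should not follow the photochemical or thermal Wolff path, insertion into the bridge CH2 groups would require three- or four-membered rings, and the ring B carbons within reach are the ipso carbon (no proton to lose) and carbons meta to the aryloxy group (not activated). The phenol is the only O–H in 15, because the C3 oxygen is tied up as the carbonyl and all other oxygens are methyl ethers. The site of etherification is fixed by the diazo carbon, and the nucleophile approaches perpendicular to the ring plane, away from the two flanking substituents that would block substitution at an aryl halide.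

Step 12
Reactants: 16 tri-O-methyl macrocycle
Product: 17 target macrocycle (CNP0114693.0): ring A 3-aryloxy-4,5-dihydroxy, ring C 2-aryloxy-3,4-dihydroxy
Conditions: BBr3 (8 equiv), CH2Cl2, −78 °C to rt; then degassed ice-water, Ar
Reagents that add atoms: none
Why: Lewis-acid cleavage of three aryl methyl ethers: BBr3 binds each methoxy oxygen and bromide attacks the methyl carbon in an SN2 step. The diaryl ether C–O bonds offer no sp3 carbon and survive; hydrolysis of the aryl borates releases both catechols.

## Compound list

1 | 2-(benzyloxy)benzyl alcohol | OCc1ccccc1OCc1ccccc1 | starting material
2 | [2-(benzyloxy)benzyl]triphenylphosphonium bromide | [Br-].C(c1ccccc1OCc1ccccc1)[P+](c1ccccc1)(c1ccccc1)c1ccccc1 | intermediate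
3 | 3-hydroxy-4,5-dimethoxybenzaldehyde | COc1cc(C=O)cc(O)c1OC | starting material
4 | 5-{2-[2-(benzyloxy)phenyl]ethenyl}-2,3-dimethoxyphenol (E/Z mixture) | COc1cc(C=Cc2ccccc2OCc2ccccc2)cc(O)c1OC | intermediate
5 | 4-fluorobenzaldehyde | O=Cc1ccc(F)cc1 | starting material
6 | 4-(5-{2-[2-(benzyloxy)phenyl]ethenyl}-2,3-dimethoxyphenoxy)benzaldehyde (E/Z mixture) | COc1cc(C=Cc2ccccc2OCc2ccccc2)cc(Oc2ccc(C=O)cc2)c1OC | intermediate
7 | 3-hydroxy-4-methoxy-2-nitrobenzaldehyde | COc1ccc(C=O)c([N+](=O)[O-])c1O | starting material
8 | 3-(benzyloxy)-4-methoxy-2-nitrobenzaldehyde | COc1ccc(C=O)c([N+](=O)[O-])c1OCc1ccccc1 | intermediate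
9 | [3-(benzyloxy)-4-methoxy-2-nitrophenyl]methanol | COc1ccc(CO)c([N+](=O)[O-])c1OCc1ccccc1 | intermediate
10 | 2-(benzyloxy)-4-(bromomethyl)-1-methoxy-3-nitrobenzene | COc1ccc(CBr)c([N+](=O)[O-])c1OCc1ccccc1 | intermediate
11 | {[3-(benzyloxy)-4-methoxy-2-nitrophenyl]methyl}triphenylphosphonium bromide | [Br-].COc1ccc(C[P+](c2ccccc2)(c2ccccc2)c2ccccc2)c([N+](=O)[O-])c1OCc1ccccc1 | intermediate
12 | 2-(benzyloxy)-4-{2-[4-(5-{2-[2-(benzyloxy)phenyl]ethenyl}-2,3-dimethoxyphenoxy)phenyl]ethenyl}-1-methoxy-3-nitrobenzene (mixture of alkene isomers) | COc1cc(C=Cc2ccccc2OCc2ccccc2)cc(Oc2ccc(C=Cc3ccc(OC)c(OCc4ccccc4)c3[N+](=O)[O-])cc2)c1OC | intermediate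
13 | 2-amino-3-{2-[4-(5-{2-(2-hydroxyphenyl)ethyl}-2,3-dimethoxyphenoxy)phenyl]ethyl}-6-methoxyphenol | COc1cc(CCc2ccccc2O)cc(Oc2ccc(CCc3ccc(OC)c(O)c3N)cc2)c1OC | intermediate
14 | 2-hydroxy-6-{2-[4-(5-{2-(2-hydroxyphenyl)ethyl}-2,3-dimethoxyphenoxy)phenyl]ethyl}-3-methoxybenzenediazonium chloride | [Cl-].COc1cc(CCc2ccccc2O)cc(Oc2ccc(CCc3ccc(OC)c(O)c3[N+]#N)cc2)c1OC | intermediate (not isolated)
15 | 6-diazo-5-{2-[4-(5-{2-(2-hydroxyphenyl)ethyl}-2,3-dimethoxyphenoxy)phenyl]ethyl}-2-methoxycyclohexa-2,4-dien-1-one | COc1cc(CCc2ccccc2O)cc(Oc2ccc(CCC3=CC=C(OC)C(=O)C3=[N+]=[N-])cc2)c1OC | intermediate
16 | tri-O-methyl macrocycle with free ring C hydroxyl | COc1cc2cc(c1OC)Oc1ccc(cc1)CCc1ccc(OC)c(O)c1Oc1ccccc1CC2 | intermediate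
17 | target macrocycle, CNP0114693.0 | Oc1cc2cc(c1O)Oc1ccc(cc1)CCc1ccc(O)c(O)c1Oc1ccccc1CC2 | target

## Step count and least certain steps

Total step count: 12. Longest linear sequence: 9 steps (7 to 17, steps 4 to 12); the other branch (1 to 17, steps 1 to 3 and 8 to 12) has 8.

**Step 11 (key step, proposed new method).** Most likely to go wrong: capture of the carbenoid by ring B in a six-membered closure (a Pschorr-like arylation giving a 9,10-dihydrophenanthrene), which has a much higher effective molarity than a 17-membered closure. Intermolecular O–H insertion leading to oligomers, and insertion into traces of water, are the next concerns. Fallback by known chemistry, setting out from 14 and coming back at 16: the diazonium solution from step 10 would be treated with aqueous KI instead of being neutralised, which replaces the diazonium group by iodine and should give 2-iodo-6-methoxy-3-{2-[4-(5-{2-(2-hydroxyphenyl)ethyl}-2,3-dimethoxyphenoxy)phenyl]ethyl}phenol F1. An intramolecular Ullmann etherification of F1 (CuI, N,N-dimethylglycine, Cs2CO3, dioxane, 100 °C, high dilution) would then form the same ring C carbon–oxygen bond and deliver 16. The ring C hydroxyl next to the iodine cannot close a ring and should stay a spectator at high dilution. This coupling is expected to be slow because of the two ortho substituents, which is why it is the reserve and not the first choice.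

**Step 10.** Most likely to go wrong: C-nitrosation of the free ring D phenol by excess nitrosating agent, or azo coupling of the diazonium ion onto that phenol if the pH rises locally during neutralisation. Fallback, setting out from 13 and coming back at 15: both phenols of 13 would be silylated (TBSCl, imidazole, DMF; the aniline nitrogen is not silylated) to give the bis(tert-butyldimethylsilyl) ether F2. Diazotisation of F2 as in step 10 would give the bis-silylated diazonium chloride F3, in which no free phenol is exposed to the nitrite. HF·pyridine in THF at 0 °C would then remove both silyl groups in acidic medium, where the diazonium ion does not couple, and neutralisation with NaHCO3 would give 15.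

**Step 9.** Most likely to go wrong: cyclisation of partly reduced nitrogen intermediates (nitroso, hydroxylamine) onto the neighbouring stilbene double bond before it is saturated, stalling of the hydrogenolysis of the hindered ring C benzyl ether once the basic aniline sits on the catalyst, and air oxidation of the aminophenol during filtration. Fallback, setting out from 12 and coming back at 13: both double bonds would first be saturated with diimide (4-methylbenzenesulfonohydrazide, NaOAc, THF/H2O, reflux), which touches neither the nitro group nor the benzyl ethers, to give the saturated nitro dibenzyl ether F4. Hydrogenation of F4 (H2, Pd/C, EtOAc/AcOH) then has only the nitro group and the two benzyl ethers to deal with and should give 13.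

**Step 2.** Most likely to go wrong: sluggish olefination because the potassium phenoxide of 3 aggregates or precipitates, with the ylide consumed by proton transfer instead of addition. Fallback, setting out from 3 and coming back at 6: the order of ether formation and olefination would be reversed. SNAr of 3 with 4-fluorobenzonitrile (K2CO3, DMF, 100 °C) would give 4-(5-formyl-2,3-dimethoxyphenoxy)benzonitrile F5, which has a single aldehyde and no acidic proton. Wittig reaction of F5 with 2 (KOtBu, 1.1 equiv, THF) would give 4-(5-{2-[2-(benzyloxy)phenyl]ethenyl}-2,3-dimethoxyphenoxy)benzonitrile F6. Reduction of the nitrile with i-Bu2AlH (toluene, −78 °C) and hydrolysis of the imine with dilute HCl would give 6. This costs one more step.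

## Further compounds

F1 | step 11 | 2-iodo-6-methoxy-3-{2-[4-(5-{2-(2-hydroxyphenyl)ethyl}-2,3-dimethoxyphenoxy)phenyl]ethyl}phenol | COc1cc(CCc2ccccc2O)cc(Oc2ccc(CCc3ccc(OC)c(O)c3I)cc2)c1OC
F2 | step 10 | 2-[(tert-butyldimethylsilyl)oxy]-6-{2-[4-(5-{2-(2-[(tert-butyldimethylsilyl)oxy]phenyl)ethyl}-2,3-dimethoxyphenoxy)phenyl]ethyl}-3-methoxyaniline | COc1cc(CCc2ccccc2O[Si](C)(C)C(C)(C)C)cc(Oc2ccc(CCc3ccc(OC)c(O[Si](C)(C)C(C)(C)C)c3N)cc2)c1OC
F3 | step 10 | 2-[(tert-butyldimethylsilyl)oxy]-6-{2-[4-(5-{2-(2-[(tert-butyldimethylsilyl)oxy]phenyl)ethyl}-2,3-dimethoxyphenoxy)phenyl]ethyl}-3-methoxybenzenediazonium chloride | [Cl-].COc1cc(CCc2ccccc2O[Si](C)(C)C(C)(C)C)cc(Oc2ccc(CCc3ccc(OC)c(O[Si](C)(C)C(C)(C)C)c3[N+]#N)cc2)c1OC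
F4 | step 9 | 2-(benzyloxy)-4-{2-[4-(5-{2-[2-(benzyloxy)phenyl]ethyl}-2,3-dimethoxyphenoxy)phenyl]ethyl}-1-methoxy-3-nitrobenzene | COc1cc(CCc2ccccc2OCc2ccccc2)cc(Oc2ccc(CCc3ccc(OC)c(OCc4ccccc4)c3[N+](=O)[O-])cc2)c1OC
F5 | step 2 | 4-(5-formyl-2,3-dimethoxyphenoxy)benzonitrile | COc1cc(C=O)cc(Oc2ccc(C#N)cc2)c1OC
F6 | step 2 | 4-(5-{2-[2-(benzyloxy)phenyl]ethenyl}-2,3-dimethoxyphenoxy)benzonitrile (E/Z mixture) | COc1cc(C=Cc2ccccc2OCc2ccccc2)cc(Oc2ccc(C#N)cc2)c1OC
A1 | alternative 1 | seco 2-aryloxybuta-1,3-diene with terminal ynone | C#CC(=O)Cc1ccc(OC)c(OC)c1Oc1ccccc1CCc1cc(OC)c(OC)c(OC(=C)C=C)c1
A2 | alternative 1 | macrocyclic 1,4-cyclohexadienyl ketone | O=C1Cc2ccc(OC)c(OC)c2Oc2ccccc2CCc2cc(OC)c(OC)c(c2)OC2=CCC1=CC2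
A3 | alternative 2 | seco bis-phenol with 3,5-dibromo-4-hydroxyphenyl ring A and 3,5-dichloro-4-hydroxyphenyl ring B | Oc1c(Br)cc(CCc2ccccc2Oc2c(CCc3cc(Cl)c(O)c(Cl)c3)ccc(OC)c2OC)cc1Br
A4 | alternative 2 | macrocyclic bromophenol diaryl ether | Brc1cc2cc(c1O)Oc1c(Cl)cc(cc1Cl)CCc1ccc(OC)c(OC)c1Oc1ccccc1CC2
A5 | alternative 3 | seco ring A aryl iodide with ortho-vinyl ring D | C=Cc1ccccc1Oc1c(CCc2ccc(Oc3cc(I)cc(OC)c3OC)cc2)ccc(OC)c1OC
A6 | alternative 3 | macrocyclic (E)-stilbene tetramethyl ether | COc1cc2cc(c1OC)Oc1ccc(cc1)CCc1ccc(OC)c(OC)c1Oc1ccccc1/C=C/2
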